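**Plan**

- Numbering used (11-oxabicyclo[8.1.0]undecane): C1/C10 are the epoxide carbons (C10 bears CH3), C2 carries the ester, C3 the isopropyl group, C4=C5 is the E-alkene, C6 is the C(OH)CH3 carbinol, C7–C9 are CH2.
- Retrosynthetic cuts, in order: the aryl O–Si bond; the ring bond C5–C6 (alkene CH to carbinol carbon), giving an acyclic (E)-alkenyl iodide/methyl ketone; the ester C–O at C2; C2–C3 (aldol); C9–C10 (sp3–sp2 coupling).
- Forward order: C9–C10 by B-alkyl Suzuki coupling, the epoxide ring by Sharpless epoxidation, C2–C3 by Evans aldol, the C4=C5–I unit by Takai olefination, then ester and ketone; the ten-membered carbocycle is closed last by a Nozaki–Hiyama–Kishi (NHK) reaction, followed by desilylation.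
- Enabling feature: C6 is a tertiary allylic carbinol (CH3, OH) bonded directly to C5 of the E-alkene inside the ten-membered ring, the retron of an alkenylmetal addition to a methyl ketone; the trans alkene keeps the metal-bearing carbon away from the C2 ester and the epoxide.
- Stereochemistry: C1/C10 from Sharpless epoxidation of a (Z)-allylic alcohol with D-(−)-tartrate; C2/C3 from the (R)-benzyloxazolidinone syn-aldol, matched with the Cornforth preference of the epoxy aldehyde; the E-alkene from Takai olefination, retained; C6 from the macrocyclic transition state of the ring closure.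

Key step: step 15

Remark: the carbinol carbon of the pentyl side chain later becomes the ring ketone, so its configuration is immaterial; the (S) alcohol is used only to keep every intermediate a single diastereomer.

**Step 1**
Reactants: 1 but-2-yn-1-ol
Product: 2 (2Z)-3-iodobut-2-en-1-ol
Conditions: NaAlH2(OCH2CH2OCH3)2, THF, 0 °C to rt; then I2, THF, −78 °C to rt
Reagents that add atoms: iodine, II
Why: hydroxyl-directed trans-hydroalumination of the propargylic alcohol places aluminium at C3 cis to the CH2O group, and iodinolysis with retention should give the (Z)-iodoalkene.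

**Step 2**
Reactants: 3 (2S)-pent-4-en-2-ol
Product: 4 4-methoxybenzyl ether of 3
Conditions: NaH, 4-methoxybenzyl chloride, Bu4NI (cat.), THF/DMF, 0 °C to rt
Reagents that add atoms: 4-methoxybenzyl chloride, COc1ccc(CCl)cc1
Why: Williamson etherification masks the latent ketone carbinol as an ether that can later be removed oxidatively without acid, and the stereocentre is not touched.

**Step 3**
Reactants: 4 4-methoxybenzyl ether of 3, 2 (2Z)-3-iodobut-2-en-1-ol
Product: 6 (2Z,7S)-7-[(4-methoxybenzyl)oxy]-3-methyloct-2-en-1-ol, via alkylborane 5 (not isolated)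
Conditions: 9-BBN, THF, 0 °C to rt; then 2, Pd(dppf)Cl2 (cat.), AsPh3, Cs2CO3, DMF/H2O, rt
Reagents that add atoms: none
Why: anti-Markovnikov hydroboration followed by B-alkyl Suzuki–Miyaura coupling, which retains the alkenyl iodide geometry and tolerates the free hydroxyl, should give the (Z)-trisubstituted allylic alcohol.

**Step 4**
Reactants: 6 (2Z,7S)-7-[(4-methoxybenzyl)oxy]-3-methyloct-2-en-1-ol
Product: 7 [(2R,3S)-3-{(4S)-4-[(4-methoxybenzyl)oxy]pentyl}-3-methyloxiran-2-yl]methanol
Conditions: Ti(OiPr)4 (cat.), D-(−)-diethyl tartrate (cat.), t-BuOOH, 4 Å molecular sieves, CH2Cl2, −20 °C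
Reagents that add atoms: tert-butyl hydroperoxide, CC(C)(C)OO
Why: Sharpless asymmetric epoxidation, in which the D-(−)-tartrate catalyst should deliver oxygen to the face giving the (2R,3S) epoxide from a (Z)-3,3-disubstituted allylic alcohol (the nerol pattern), and the Z geometry gives the cis relation of the chain and the CH2OH carbon.

**Step 5**
Reactants: 7 [(2R,3S)-3-{(4S)-4-[(4-methoxybenzyl)oxy]pentyl}-3-methyloxiran-2-yl]methanol
Product: 8 (2S,3S)-3-{(4S)-4-[(4-methoxybenzyl)oxy]pentyl}-3-methyloxirane-2-carbaldehyde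
Conditions: Dess–Martin periodinane, NaHCO3, CH2Cl2, 0 °C to rt
Reagents that add atoms: none
Why: buffered Dess–Martin oxidation should give the epoxy aldehyde without acid or base that could open or epimerise the epoxide.

**Step 6**
Reactants: 9 (4R)-4-benzyl-1,3-oxazolidin-2-one, 10 3-methylbutanoyl chloride
Product: 11 (4R)-4-benzyl-3-(3-methylbutanoyl)-1,3-oxazolidin-2-one
Conditions: n-BuLi, THF, −78 °C; then 10, −78 to 0 °C
Reagents that add atoms: none
Why: N-acylation of the lithiated oxazolidinone is the standard entry to the Evans imide.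

**Step 7**
Reactants: 11 (4R)-4-benzyl-3-(3-methylbutanoyl)-1,3-oxazolidin-2-one, 8 (2S,3S)-3-{(4S)-4-[(4-methoxybenzyl)oxy]pentyl}-3-methyloxirane-2-carbaldehyde
Product: 13 (4R)-4-benzyl-3-[(2R,3R)-3-hydroxy-3-[(2R,3S)-3-{(4S)-4-[(4-methoxybenzyl)oxy]pentyl}-3-methyloxiran-2-yl]-2-(propan-2-yl)propanoyl]-1,3-oxazolidin-2-one, via boron enolate 12 (not isolated)
Conditions: Bu2BOTf, Et3N, CH2Cl2, −78 to 0 °C; then 8, −78 to 0 °C; pH 7 buffer, MeOH, H2O2, 0 °C
Reagents that add atoms: none
Why: Evans syn-aldol through the (Z)-boron enolate and a Zimmerman–Traxler chair, in which the (R) auxiliary sets both new centres (2R,3R, syn) and this sense coincides with the Cornforth preference of the α-oxygenated aldehyde for a carbinol anti to the epoxide oxygen, so the case should be matched.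

**Step 8**
Reactants: 13 aldol adduct
Product: 14 (1R,2S)-1-[(2R,3S)-3-{(4S)-4-[(4-methoxybenzyl)oxy]pentyl}-3-methyloxiran-2-yl]-2-(propan-2-yl)propane-1,3-diol
Conditions: LiBH4, MeOH, THF, 0 °C
Reagents that add atoms: none
Why: reductive cleavage of the imide by LiBH4 is selective for the exocyclic carbonyl and should leave the hindered trisubstituted epoxide intact at 0 °C while releasing the auxiliary for recovery.

**Step 9**
Reactants: 14 diol
Product: 15 (2R,3R)-3-hydroxy-3-[(2R,3S)-3-{(4S)-4-[(4-methoxybenzyl)oxy]pentyl}-3-methyloxiran-2-yl]-2-(propan-2-yl)propanal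
Conditions: TEMPO (cat.), PhI(OAc)2, CH2Cl2, rt
Reagents that add atoms: none
Why: the oxoammonium (TEMPO) oxidation is selective for the primary over the hindered secondary alcohol and should give the β-hydroxy aldehyde, which is used crude to avoid epimerisation at the α-carbon.

**Step 10**
Reactants: 15 β-hydroxy aldehyde
Product: 16 (1R,2S,3E)-4-iodo-1-[(2R,3S)-3-{(4S)-4-[(4-methoxybenzyl)oxy]pentyl}-3-methyloxiran-2-yl]-2-(propan-2-yl)but-3-en-1-ol
Conditions: CrCl2, CHI3, THF/1,4-dioxane, 0 °C to rt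
Reagents that add atoms: iodoform, IC(I)I
Why: Takai olefination with the geminal dichromium reagent is E-selective, aldehyde-specific and tolerant of free hydroxyl groups, so it should give the (E)-alkenyl iodide without protection of the carbinol.

**Step 11**
Reactants: 17 4-hydroxybenzoic acid
Product: 19 4-[(tert-butyldimethylsilyl)oxy]benzoic acid, via bis-silyl derivative 18 (not isolated)
Conditions: TBSCl, imidazole, DMF, rt; then AcOH/THF/H2O, rt
Reagents that add atoms: tert-butyldimethylsilyl chloride, CC(C)(C)[Si](C)(C)Cl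
Why: exhaustive silylation followed by selective hydrolysis of the much more labile silyl ester should leave the aryl silyl ether in place.

**Step 12**
Reactants: 16 alkenyl iodide alcohol, 19 4-[(tert-butyldimethylsilyl)oxy]benzoic acid
Product: 21 (1R,2S,3E)-4-iodo-1-[(2R,3S)-3-{(4S)-4-[(4-methoxybenzyl)oxy]pentyl}-3-methyloxiran-2-yl]-2-(propan-2-yl)but-3-en-1-yl 4-[(tert-butyldimethylsilyl)oxy]benzoate, via mixed anhydride 20 (not isolated)
Conditions: 19, 2,4,6-trichlorobenzoyl chloride, Et3N, THF, rt; then 16, DMAP, toluene, rt to 40 °C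
Reagents that add atoms: none
Why: Yamaguchi esterification acylates the hindered secondary alcohol at oxygen, hence with retention at carbon, under mildly basic conditions that should not harm the epoxide, the alkenyl iodide or the aryl silyl ether.

**Step 13**
Reactants: 21 ester
Product: 22 (1R,2S,3E)-1-[(2R,3S)-3-[(4S)-4-hydroxypentyl]-3-methyloxiran-2-yl]-4-iodo-2-(propan-2-yl)but-3-en-1-yl 4-[(tert-butyldimethylsilyl)oxy]benzoate
Conditions: DDQ, CH2Cl2/pH 7 phosphate buffer, 0 °C
Reagents that add atoms: none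
Why: oxidative cleavage of the 4-methoxybenzyl ether with DDQ under buffered conditions is neutral, so the epoxide, ester, alkenyl iodide and aryl silyl ether should survive.

**Step 14**
Reactants: 22 secondary alcohol
Product: 23 (1R,2S,3E)-4-iodo-1-[(2R,3S)-3-methyl-3-(4-oxopentyl)oxiran-2-yl]-2-(propan-2-yl)but-3-en-1-yl 4-[(tert-butyldimethylsilyl)oxy]benzoate
Conditions: Dess–Martin periodinane, NaHCO3, CH2Cl2, 0 °C to rt
Reagents that add atoms: none
Why: buffered Dess–Martin oxidation unveils the methyl ketone (removing the auxiliary stereocentre) without the acid that would turn a 6,7-epoxy ketone into a bicyclic ketal.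

**Step 15**
Reactants: 23 alkenyl iodide methyl ketone
Product: 25 (1R,2R,3S,4E,6R,10S)-6-hydroxy-6,10-dimethyl-3-(propan-2-yl)-11-oxabicyclo[8.1.0]undec-4-en-2-yl 4-[(tert-butyldimethylsilyl)oxy]benzoate, via alkenylchromium dichloride 24 (not isolated)
Conditions: CrCl2 (excess), NiCl2 (cat.), degassed DMSO, slow addition of 23 to 0.002 M, rt to 45 °C; aqueous ethylenediamine work-up
Reagents that add atoms: none
Why: NiCl2 is reduced by CrCl2 to zerovalent nickel, which inserts into the C–I bond, and transmetalation gives the (E)-alkenylchromium dichloride 24 (trivalent chromium) with retention of geometry; this adds to the methyl ketone through a four-centred transition state, so two electrophilic carbons are joined by reductive polarity reversal (Nozaki–Hiyama–Kishi reaction). The closest known reaction type is the NHK macrocyclisation of alkenyl iodides onto aldehydes to form medium rings, together with NHK cyclisations onto ketones. The ten-membered carbocycle closes in the 10-exo-trig mode at the carbonyl carbon. The new carbinol centre C6 (target numbering) is set by the substrate: allylic strain should put the C3–H in the plane of the alkene so that the (S) centre C3 fixes the alkene face spanned by the tether, the solvated chromium must stay on the open outer face and draws the carbonyl oxygen outward and away from the tether, and the methyl group then lies toward the alkene, which corresponds to (R). The step needs chemoselectivity for the ketone over the aryl ester, the epoxide and the silyl ether, which the low basicity and carbonyl selectivity of alkenylchromium reagents should provide, helped by the E geometry that keeps the metal-bearing carbon out of reach of the C2 ester carbonyl. It also needs ring closure to outrun dimerisation, which slow addition at high dilution and the turn imposed by the cis-epoxide should secure.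

**Step 16**
Reactants: 25 silyl-protected macrocycle
Product: 26 (1R,2R,3S,4E,6R,10S)-6-hydroxy-6,10-dimethyl-3-(propan-2-yl)-11-oxabicyclo[8.1.0]undec-4-en-2-yl 4-hydroxybenzoate
Conditions: TBAF, AcOH, THF, 0 °C
Reagents that add atoms: none
Why: fluoride-mediated desilylation cleaves the aryl silyl ether rapidly, and the acetic acid buffer should protect the ester, the epoxide and the tertiary allylic alcohol from the basic phenoxide.

**Compound list**

1 | but-2-yn-1-ol | CC#CCO | starting material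
2 | (2Z)-3-iodobut-2-en-1-ol | C/C(I)=C/CO | intermediate
3 | (2S)-pent-4-en-2-ol | C[C@H](O)CC=C | starting material
4 | 1-methoxy-4-({[(2S)-pent-4-en-2-yl]oxy}methyl)benzene | C[C@H](OCc1ccc(OC)cc1)CC=C | intermediate
5 | 9-{(4S)-4-[(4-methoxybenzyl)oxy]pentyl}-9-borabicyclo[3.3.1]nonane | C[C@H](OCc1ccc(OC)cc1)CCCB1C2CCCC1CCC2 | intermediate
6 | (2Z,7S)-7-[(4-methoxybenzyl)oxy]-3-methyloct-2-en-1-ol | C/C(CCC[C@H](C)OCc1ccc(OC)cc1)=C/CO | intermediate
7 | [(2R,3S)-3-{(4S)-4-[(4-methoxybenzyl)oxy]pentyl}-3-methyloxiran-2-yl]methanol | OC[C@@H]1[C@@](CCC[C@H](C)OCc2ccc(OC)cc2)(C)O1 | intermediate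
8 | (2S,3S)-3-{(4S)-4-[(4-methoxybenzyl)oxy]pentyl}-3-methyloxirane-2-carbaldehyde | O=C[C@@H]1[C@@](CCC[C@H](C)OCc2ccc(OC)cc2)(C)O1 | intermediate
9 | (4R)-4-benzyl-1,3-oxazolidin-2-one | O=C1N[C@H](Cc2ccccc2)CO1 | starting material
10 | 3-methylbutanoyl chloride | CC(C)CC(Cl)=O | starting material
11 | (4R)-4-benzyl-3-(3-methylbutanoyl)-1,3-oxazolidin-2-one | CC(C)CC(=O)N1[C@H](Cc2ccccc2)COC1=O | intermediate
12 | (Z)-dibutylboron enolate of 11 | CC(C)/C=C(\OB(CCCC)CCCC)N1[C@H](Cc2ccccc2)COC1=O | intermediate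
13 | (4R)-4-benzyl-3-[(2R,3R)-3-hydroxy-3-[(2R,3S)-3-{(4S)-4-[(4-methoxybenzyl)oxy]pentyl}-3-methyloxiran-2-yl]-2-(propan-2-yl)propanoyl]-1,3-oxazolidin-2-one | CC(C)[C@@H](C(=O)N1[C@H](Cc2ccccc2)COC1=O)[C@H]([C@@H]1[C@@](CCC[C@H](C)OCc2ccc(OC)cc2)(C)O1)O | intermediate
14 | (1R,2S)-1-[(2R,3S)-3-{(4S)-4-[(4-methoxybenzyl)oxy]pentyl}-3-methyloxiran-2-yl]-2-(propan-2-yl)propane-1,3-diol | CC(C)[C@@H](CO)[C@H]([C@@H]1[C@@](CCC[C@H](C)OCc2ccc(OC)cc2)(C)O1)O | intermediate
15 | (2R,3R)-3-hydroxy-3-[(2R,3S)-3-{(4S)-4-[(4-methoxybenzyl)oxy]pentyl}-3-methyloxiran-2-yl]-2-(propan-2-yl)propanal | CC(C)[C@@H](C=O)[C@H]([C@@H]1[C@@](CCC[C@H](C)OCc2ccc(OC)cc2)(C)O1)O | intermediate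
16 | (1R,2S,3E)-4-iodo-1-[(2R,3S)-3-{(4S)-4-[(4-methoxybenzyl)oxy]pentyl}-3-methyloxiran-2-yl]-2-(propan-2-yl)but-3-en-1-ol | CC(C)[C@@H](/C=C/I)[C@H]([C@@H]1[C@@](CCC[C@H](C)OCc2ccc(OC)cc2)(C)O1)O | intermediate
17 | 4-hydroxybenzoic acid | O=C(O)c1ccc(O)cc1 | starting material
18 | tert-butyldimethylsilyl 4-[(tert-butyldimethylsilyl)oxy]benzoate | CC(C)(C)[Si](C)(C)OC(=O)c1ccc(O[Si](C)(C)C(C)(C)C)cc1 | intermediate
19 | 4-[(tert-butyldimethylsilyl)oxy]benzoic acid | O=C(O)c1ccc(O[Si](C)(C)C(C)(C)C)cc1 | intermediate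
20 | 4-[(tert-butyldimethylsilyl)oxy]benzoic 2,4,6-trichlorobenzoic anhydride | O=C(OC(=O)c1c(Cl)cc(Cl)cc1Cl)c1ccc(O[Si](C)(C)C(C)(C)C)cc1 | intermediate
21 | (1R,2S,3E)-4-iodo-1-[(2R,3S)-3-{(4S)-4-[(4-methoxybenzyl)oxy]pentyl}-3-methyloxiran-2-yl]-2-(propan-2-yl)but-3-en-1-yl 4-[(tert-butyldimethylsilyl)oxy]benzoate | CC(C)[C@@H](/C=C/I)[C@H]([C@@H]1[C@@](CCC[C@H](C)OCc2ccc(OC)cc2)(C)O1)OC(=O)c1ccc(O[Si](C)(C)C(C)(C)C)cc1 | intermediate
22 | (1R,2S,3E)-1-[(2R,3S)-3-[(4S)-4-hydroxypentyl]-3-methyloxiran-2-yl]-4-iodo-2-(propan-2-yl)but-3-en-1-yl 4-[(tert-butyldimethylsilyl)oxy]benzoate | CC(C)[C@@H](/C=C/I)[C@H]([C@@H]1[C@@](CCC[C@H](C)O)(C)O1)OC(=O)c1ccc(O[Si](C)(C)C(C)(C)C)cc1 | intermediate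
23 | (1R,2S,3E)-4-iodo-1-[(2R,3S)-3-methyl-3-(4-oxopentyl)oxiran-2-yl]-2-(propan-2-yl)but-3-en-1-yl 4-[(tert-butyldimethylsilyl)oxy]benzoate | CC(C)[C@@H](/C=C/I)[C@H]([C@@H]1[C@@](CCCC(C)=O)(C)O1)OC(=O)c1ccc(O[Si](C)(C)C(C)(C)C)cc1 | intermediate
24 | (E)-alkenylchromium dichloride derived from 23 | CC(C)[C@@H](/C=C/[Cr](Cl)Cl)[C@H]([C@@H]1[C@@](CCCC(C)=O)(C)O1)OC(=O)c1ccc(O[Si](C)(C)C(C)(C)C)cc1 | intermediate
25 | (1R,2R,3S,4E,6R,10S)-6-hydroxy-6,10-dimethyl-3-(propan-2-yl)-11-oxabicyclo[8.1.0]undec-4-en-2-yl 4-[(tert-butyldimethylsilyl)oxy]benzoate | CC(C)[C@H]1/C=C/[C@](C)(O)CCC[C@]2(C)O[C@@H]2[C@@H]1OC(=O)c1ccc(O[Si](C)(C)C(C)(C)C)cc1 | intermediate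
26 | (1R,2R,3S,4E,6R,10S)-6-hydroxy-6,10-dimethyl-3-(propan-2-yl)-11-oxabicyclo[8.1.0]undec-4-en-2-yl 4-hydroxybenzoate | CC(C)[C@H]1/C=C/[C@](C)(O)CCC[C@]2(C)O[C@@H]2[C@@H]1OC(=O)c1ccc(O)cc1 | target

**Step count**

Total: 16 steps. Longest linear sequence: 13 steps (from 3 through steps 2, 3, 4, 5, 7, 8, 9, 10, 12, 13, 14, 15 and 16).

**Steps most likely to fail**

Step 15 (ring closure). Addition of the alkenylchromium to the ketone may be slow, so that protonation of the organometal or intermolecular coupling competes. Chromium salts acting as Lewis acids may let the ketone oxygen or chloride open the epoxide. The ketone may also be attacked on the wrong face. The fallback closes the ring before acylation, on a substrate without the ester and with a bulky silyl ether that changes the conformational bias. It sets out from 16. Silylation (Et3SiCl, imidazole, DMF) should give the triethylsilyl ether of 16 F1. DDQ in buffered CH2Cl2 should give the side-chain alcohol F2, and Dess–Martin oxidation the methyl ketone F3. NHK cyclisation (CrCl2, NiCl2 cat., DMSO, high dilution) should give the macrocyclic silyl ether F4. TBAF then frees the macrocyclic diol F5, whose secondary hydroxyl alone should be acylated with 19 under the Yamaguchi conditions of step 12 (via 20); the tertiary carbinol is inert. The fallback returns to the route at 25.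

Step 7 (aldol). The dialkylboron triflate may open the acid-sensitive trisubstituted epoxide, and the facial control may be eroded if the aldehyde epimerises or the pairing is less well matched than expected. The fallback replaces the aldol by a Lewis-acid-free allylboration and sets out from 8. (Z)-4-Methylpent-2-ene is metalated at its methyl group (n-BuLi, KOtBu, THF, −78 to −50 °C) and trapped with 2-isopropoxy-4,4,5,5-tetramethyl-1,3,2-dioxaborolane to give 4,4,5,5-tetramethyl-2-[(2Z)-4-methylpent-2-en-1-yl]-1,3,2-dioxaborolane F6. Its addition to 8 in toluene at rt proceeds through a closed chair, so the Z geometry should give the syn relation of hydroxyl and isopropyl, and the Cornforth preference of the epoxy aldehyde the anti relation to the epoxide oxygen, giving the homoallylic alcohol F7. Lemieux–Johnson cleavage of its terminal alkene (OsO4 cat., NaIO4, 2,6-lutidine, dioxane/H2O) returns to the route at 15.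

Step 10 (Takai olefination of the unprotected β-hydroxy aldehyde). Retro-aldol cleavage, dehydration or epimerisation at the α-carbon may occur before olefination. The fallback carries the carbinol as a silyl ether through the redox steps and sets out from 13. Silylation (Et3SiOTf, 2,6-lutidine, CH2Cl2, −78 °C) should give the triethylsilyl ether of 13 F8. LiBH4 should give the primary alcohol F9, Dess–Martin oxidation the β-silyloxy aldehyde F10, and Takai olefination (CrCl2, CHI3) the triethylsilyl ether of 16 F1. TBAF buffered with AcOH then returns to the route at 16.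

**Further compounds**

F1 | step 15 | triethyl{[(1R,2S,3E)-4-iodo-1-[(2R,3S)-3-{(4S)-4-[(4-methoxybenzyl)oxy]pentyl}-3-methyloxiran-2-yl]-2-(propan-2-yl)but-3-en-1-yl]oxy}silane | CC(C)[C@@H](/C=C/I)[C@H]([C@@H]1[C@@](CCC[C@H](C)OCc2ccc(OC)cc2)(C)O1)O[Si](CC)(CC)CC
F2 | step 15 | (2S)-5-[(2S,3R)-3-[(1R,2S,3E)-4-iodo-2-(propan-2-yl)-1-[(triethylsilyl)oxy]but-3-en-1-yl]-2-methyloxiran-2-yl]pentan-2-ol | CC(C)[C@@H](/C=C/I)[C@H]([C@@H]1[C@@](CCC[C@H](C)O)(C)O1)O[Si](CC)(CC)CC
F3 | step 15 | 5-[(2S,3R)-3-[(1R,2S,3E)-4-iodo-2-(propan-2-yl)-1-[(triethylsilyl)oxy]but-3-en-1-yl]-2-methyloxiran-2-yl]pentan-2-one | CC(C)[C@@H](/C=C/I)[C@H]([C@@H]1[C@@](CCCC(C)=O)(C)O1)O[Si](CC)(CC)CC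
F4 | step 15 | (1R,2R,3S,4E,6R,10S)-6,10-dimethyl-3-(propan-2-yl)-2-[(triethylsilyl)oxy]-11-oxabicyclo[8.1.0]undec-4-en-6-ol | CC(C)[C@H]1/C=C/[C@](C)(O)CCC[C@]2(C)O[C@@H]2[C@@H]1O[Si](CC)(CC)CC
F5 | step 15 | (1R,2R,3S,4E,6R,10S)-6,10-dimethyl-3-(propan-2-yl)-11-oxabicyclo[8.1.0]undec-4-ene-2,6-diol | CC(C)[C@H]1/C=C/[C@](C)(O)CCC[C@]2(C)O[C@@H]2[C@@H]1O
F6 | step 7 | 4,4,5,5-tetramethyl-2-[(2Z)-4-methylpent-2-en-1-yl]-1,3,2-dioxaborolane | CC(C)/C=C\CB1OC(C)(C)C(C)(C)O1
F7 | step 7 | (1R,2S)-1-[(2R,3S)-3-{(4S)-4-[(4-methoxybenzyl)oxy]pentyl}-3-methyloxiran-2-yl]-2-(propan-2-yl)but-3-en-1-ol | CC(C)[C@@H](C=C)[C@H]([C@@H]1[C@@](CCC[C@H](C)OCc2ccc(OC)cc2)(C)O1)O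
F8 | step 10 | (4R)-4-benzyl-3-[(2R,3R)-3-[(2R,3S)-3-{(4S)-4-[(4-methoxybenzyl)oxy]pentyl}-3-methyloxiran-2-yl]-2-(propan-2-yl)-3-[(triethylsilyl)oxy]propanoyl]-1,3-oxazolidin-2-one | CC(C)[C@@H](C(=O)N1[C@H](Cc2ccccc2)COC1=O)[C@H]([C@@H]1[C@@](CCC[C@H](C)OCc2ccc(OC)cc2)(C)O1)O[Si](CC)(CC)CC
F9 | step 10 | (2S,3R)-3-[(2R,3S)-3-{(4S)-4-[(4-methoxybenzyl)oxy]pentyl}-3-methyloxiran-2-yl]-2-(propan-2-yl)-3-[(triethylsilyl)oxy]propan-1-ol | CC(C)[C@@H](CO)[C@H]([C@@H]1[C@@](CCC[C@H](C)OCc2ccc(OC)cc2)(C)O1)O[Si](CC)(CC)CC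
F10 | step 10 | (2R,3R)-3-[(2R,3S)-3-{(4S)-4-[(4-methoxybenzyl)oxy]pentyl}-3-methyloxiran-2-yl]-2-(propan-2-yl)-3-[(triethylsilyl)oxy]propanal | CC(C)[C@@H](C=O)[C@H]([C@@H]1[C@@](CCC[C@H](C)OCc2ccc(OC)cc2)(C)O1)O[Si](CC)(CC)CC
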